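The substrate was what I followed, one molecule at a time. At its fork it either became target or turned into the other conformer, which led towards the side products.

| setting | eta | epsilon | alpha | elm | larch | oak | cedar |
|---|---|---|---|---|---|---|---|
| substrate | 0.0058 M | 0.028 M | 0.14 M | 0.0060 M | 0.015 M | 0.050 M | 0.15 M |
| remark | run made earlier | run made earlier | run made earlier |  |  |  |  |
| time |  |  |  | 3.0 min | 3.0 min | 3.0 min | 3.0 min |

| run | time / min | target / % | substrate / % |
|---|---|---|---|
| eta | 0.250 | 65 | 22 |
| eta | 0.500 | 77 | 2 |
| eta | 1.33 | 83 | 1 |
| eta | 3.00 | 80 | 0 |
| epsilon | 0.417 | 76 | 7 |
| epsilon | 1.00 | 79 | 0 |
| epsilon | 2.00 | 79 | 1 |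
| epsilon | 3.00 | 81 | 1 |
| alpha | 0.250 | 65 | 22 |
| alpha | 0.500 | 79 | 2 |
| alpha | 1.33 | 84 | 1 |
| alpha | 3.00 | 80 | 3 |

(standard deviation of a reading: 2 percentage points)

- amounts and yields of target count crystals too
- given per volume of solution although it is solid: crystals
- the earlier runs were read with a standard deviation of 2 percentage points
- what may be going on: substrate <-> other conformer; substrate -> target; other conformer -> isomer of the product; other conformer <-> third conformer; third conformer -> third product; crystals <-> target
- a step back or a flat step of under half a percent of the largest counts as no turn
- the concentration of target that is asked is that of its free form alone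
- "hardly changes" means that all values lie within two and a half points (for a concentration: within two and a half percent of the largest)
- a step back or a flat step of under half a percent of the largest counts as no turn

- [target] (only what is free in solution) at the end for elm, larch, oak, cedar, in this order
- how the row runs (hardly changes / rises, then falls / falls all the way / rises all the way / falls, then rises)

I reckoned the chance of taking the target branch in two ways from different readings. The first used an early reading. At 0.250 min the eta run showed 65% target and 22% substrate, so of the material that had left the substrate, 83.3% was target. The alpha run gave 83.3% at that time, from 24.1 times the charge, so I took the fork as independent of charge across these runs.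

The second way used the end of the runs, where the last target readings of the three runs averaged 80.3%. I carried this as the fork share, the fraction of the charge that ends as target, crystals counted; the usual term for such a branching is selectivity.

The two ways parted by 3 percentage points, on readings with a scatter of 2 points. Each early ratio rested on a single pair of readings, whereas the end value rested on three runs, so I kept the end value.

Both ways counted crystals as target. The fork share gave me total target of 0.00482 M, 0.0120 M, 0.0402 M and 0.120 M for elm, larch, oak and cedar. These were totals, and the runs gave me no solubility with which to turn them into free target.

The forecast was 0.0048 M, 0.012 M, 0.04 M and 0.12 M, with a row that rises all the way, and it added: "Any saturation cap would flatten the top end, most likely at cedar and perhaps at oak".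

The flask gave 0.00486 M, 0.0122 M, 0.0130 M and 0.0130 M, a row that rises all the way under the stated margin.

    substrate ⇌ other conformer (K = 13.0, k = 0.0200 s⁻¹)
    substrate → target (k = 0.0850 s⁻¹)
    other conformer → isomer of the product (k = 0.180 s⁻¹)
    other conformer ⇌ third conformer (K = 0.790, k = 0.00230 s⁻¹)
    third conformer → third product (k = 0.0130 s⁻¹)
    crystals ⇌ target, rate k6*(cs6 - [target]) while solid is left; crystals form when [target] > cs6 (solubility = 13.0 mM, k = 0.830 s⁻¹)

Free target in oak stood at 0.0130 M, against 0.04 M in the forecast, and this matched the solubility of 13 mM. As a fraction of its charge, oak held 26.0% free, and the fork share less this left 54.3% for the solid, where oak held crystals at 55.1% after 3.00 min. Cedar held 8.67% of its charge free, so the fork share left 71.7% for the solid, and cedar held crystals at 72.4% after 3.00 min.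

(The runs stem from a simulated flask for substances that don't exist; the scatter is artificial.)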